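**Plan**

- Retrosynthesis: the carbinol methyl and the vinylic methyl of the decalin are cut first (spiro-epoxide from an exocyclic alkene, alkenyl triflate from a ketone). Next comes the bond between the gem-dimethyl carbon and the neighbouring ring-fusion CH, then the CH2–C(sp2) bond of the two-carbon linker, and last the oxepane C–O and cyclohexane C–C bonds of the other half, which lead back to a farnesol diepoxide.
- Enabling feature: in the decalin the quaternary CMe2 carbon is bonded to the ring-fusion CH that lies β to the ring carbon carrying the vinylic methyl. With that carbon as a ketone, the fusion CH is the β-carbon of a 2-alkylcyclohexenone and the CMe2 carbon is a tertiary radical born from an isopropenyl group.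
- Forward: oxepane and fused cyclohexane arise together in one epoxide cascade; a 4-substituted cyclohexenone is made separately; the halves are joined by B-alkyl Suzuki coupling; the second decalin ring is closed by the radical conjugate cyclisation; two carbonyl carbons then become C(Me)=CH and C(Me)OH.
- Stereochemistry: Shi epoxidation sets three epoxide centres and the chair-like cascade relays them to all five centres of the oxepane half. A chiral lithium amide desymmetrises the cyclohexanone; that centre directs the cis ring fusion and the α-carbon in the cyclisation; convex-face epoxidation sets the tertiary carbinol.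

Key step: step 16

Assumption: lithium (R,R)-bis(1-phenylethyl)amide is taken to give the (S)-enol ether 8, as it does with 4-tert-butylcyclohexanone; if the sense is opposite, the (S,S)-amine is used.
Remark: commercial 1 is a cis/trans mixture and both isomers converge at ketone 7; the minor enantiomer left by step 5 becomes a diastereomer after step 15 and is to be removed there by chromatography.
Remark: farnesol locants C1–C12 are kept for the oxepane half; the decalin carbons are named by their role.

**Route**

Step 1
Reactants: 1 ethyl 4-hydroxycyclohexanecarboxylate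
Product: 2 4-hydroxy-N-methoxy-N-methylcyclohexanecarboxamide
Conditions: MeNH(OMe)·HCl, i-PrMgCl (excess), THF, −20 → 0 °C
Reagents that add atoms: N,O-dimethylhydroxylamine hydrochloride, CNOC.Cl
Why: The chloromagnesium amide of N,O-dimethylhydroxylamine displaces ethoxide from the ester (Weinreb amide formation), the free hydroxyl only consuming one more equivalent of i-PrMgCl.

Step 2
Reactants: 2 4-hydroxy-N-methoxy-N-methylcyclohexanecarboxamide; 3 4-bromo-2-methylbut-1-ene
Product: 5 1-(4-hydroxycyclohexyl)-4-methylpent-4-en-1-one, via (3-methylbut-3-en-1-yl)magnesium bromide 4 (not isolated)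
Conditions: 3, Mg, THF, rt; 2, i-PrMgCl (1 equiv), THF, 0 °C, then 4, 0 °C → rt; aq. NH4Cl
Reagents that add atoms: none
Why: Once the hydroxyl is capped as its magnesium alkoxide, the Grignard reagent adds once to the Weinreb amide (Weinreb ketone synthesis) because the chelated tetrahedral adduct survives until work-up.

Step 3
Reactants: 5 1-(4-hydroxycyclohexyl)-4-methylpent-4-en-1-one
Product: 6 4-[2-(3-methylbut-3-en-1-yl)-1,3-dioxolan-2-yl]cyclohexan-1-ol
Conditions: HOCH2CH2OH, TsOH·H2O (cat.), benzene, reflux, Dean–Stark
Reagents that add atoms: ethylene glycol, OCCO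
Why: Acid-catalysed ketalisation with azeotropic removal of water masks the side-chain ketone, so that the later enone carries no γ-hydrogen activated by a second carbonyl, and the isopropenyl group is expected to tolerate the catalytic acid.

Step 4
Reactants: 6 4-[2-(3-methylbut-3-en-1-yl)-1,3-dioxolan-2-yl]cyclohexan-1-ol
Product: 7 4-[2-(3-methylbut-3-en-1-yl)-1,3-dioxolan-2-yl]cyclohexan-1-one
Conditions: TPAP (cat.), NMO, 4 Å MS, CH2Cl2, rt
Reagents that add atoms: none
Why: Ley–Griffith oxidation of the secondary alcohol under neutral conditions should give the Cs-symmetric 4-substituted cyclohexanone without touching ketal or alkene.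

Step 5
Reactants: 7 4-[2-(3-methylbut-3-en-1-yl)-1,3-dioxolan-2-yl]cyclohexan-1-one
Product: 8 (S)-trimethylsilyl enol ether of 7
Conditions: (R,R)-bis(1-phenylethyl)amine, n-BuLi, LiCl, THF, −78 °C; TMSCl, then 7 (internal quench), −78 °C
Reagents that add atoms: chlorotrimethylsilane, C[Si](C)(C)Cl
Why: Asymmetric deprotonation by the C2-symmetric chiral lithium amide with in situ silylation distinguishes the two enantiotopic axial α-hydrogens of the chair locked by the bulky equatorial substituent, which sets the ring stereocentre that becomes the ring-fusion CH next to the carbinol carbon.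

Step 6
Reactants: 8 (S)-trimethylsilyl enol ether of 7
Product: 9 (4S)-4-[2-(3-methylbut-3-en-1-yl)-1,3-dioxolan-2-yl]cyclohex-2-en-1-one
Conditions: Pd(OAc)2 (10 mol%), O2 (1 atm), DMSO, rt
Reagents that add atoms: none
Why: Saegusa–Ito oxidation turns the silyl enol ether regiospecifically into the enone on the side fixed in step 5, so the enantiotopic choice is carried into the (4S)-enone without touching the stereocentre.

Step 7
Reactants: 9 (4S)-4-[2-(3-methylbut-3-en-1-yl)-1,3-dioxolan-2-yl]cyclohex-2-en-1-one
Product: 10 (4S)-2-iodo-4-[2-(3-methylbut-3-en-1-yl)-1,3-dioxolan-2-yl]cyclohex-2-en-1-one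
Conditions: I2, pyridine, CH2Cl2, 0 °C → rt; aq. Na2S2O3/NaHCO3
Reagents that add atoms: iodine, II
Why: Pyridine-mediated α-iodination of the enone (conjugate addition of pyridine, iodination of the enolate, elimination) installs the vinyl iodide for the sp3–sp2 coupling and leaves the γ-stereocentre alone.

Step 8
Reactants: 11 (2E,6E)-farnesol
Product: 12 tert-butyl (2E,6E)-farnesyl carbonate
Conditions: Boc2O, DMAP (cat.), CH2Cl2, 0 °C → rt
Reagents that add atoms: di-tert-butyl dicarbonate, CC(C)(C)OC(=O)OC(=O)OC(C)(C)C
Why: DMAP-catalysed acylation gives the allylic tert-butyl carbonate, which later deactivates the 2,3-alkene towards epoxidation and serves as the internal oxygen nucleophile.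

Step 9
Reactants: 12 tert-butyl (2E,6E)-farnesyl carbonate
Product: 13 (6S,7S,10S)-6,7:10,11-diepoxide of 12
Conditions: ent-Shi ketone (from L-sorbose, 0.3–0.5 equiv), Oxone, K2CO3, Bu4NHSO4, MeCN/DMM/aq. borate–EDTA buffer, 0 °C
Reagents that add atoms: Oxone (potassium peroxymonosulfate), [K+].[O-]S(=O)(=O)OO
Why: Shi asymmetric epoxidation with the enantiomer of the fructose-derived ketone should epoxidise the two electron-rich trisubstituted alkenes to the (S,S)-epoxides under reagent control, while the 2,3-alkene, deactivated inductively by the allylic carbonate, is expected to be spared.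

Step 10
Reactants: 13 (6S,7S,10S)-6,7:10,11-diepoxide of 12
Product: 14 trans-fused oxepane–cyclohexane bicycle with a cyclic carbonate across C1–O and C3–O and a trimethylsilyl ether at C10
Conditions: TMSOTf, 2,6-di-tert-butyl-4-methylpyridine, CH2Cl2, −78 °C; aq. NaHCO3
Reagents that add atoms: trimethylsilyl trifluoromethanesulfonate, C[Si](C)(C)OS(=O)(=O)C(F)(F)F
Why: Proposed new method: silylation of the 10,11-epoxide lets the 6,7-epoxide oxygen open it at tertiary C11 to a bicyclic epoxonium ion, the 2,3-alkene attacks tertiary C7 of this ion with inversion through a chair (C2–C7 bond, oxepane and cyclohexane formed), and the tertiary cation at C3 is captured anti by the carbonate carbonyl oxygen with loss of isobutene, so that the E-alkene fixes C2–H axial, C1 equatorial, C3–O equatorial and C3–Me axial; the closest known reaction types are the silyl-triflate-promoted tandem oxa-/carbacyclisation of 1,5-diepoxy alkenes that ends by proton loss, and the capture of cations by tert-butyl carbonates in iodocarbonate cyclisations and carbonate-terminated epoxide cascades, the new element being their combination in one relay.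

Step 11
Reactants: 14 cyclic carbonate silyl ether
Product: 15 triol of the oxepane half (C1–OH, C3–OH, C10–OH)
Conditions: K2CO3 (cat.), MeOH, rt
Reagents that add atoms: none
Why: Base-catalysed methanolysis (transesterification) should open the cyclic carbonate and cleave the trimethylsilyl ether without affecting the ring system.

Step 12
Reactants: 15 triol of the oxepane half
Product: 16 C1 aldehyde with free C3 and C10 hydroxyls
Conditions: TEMPO (cat.), PhI(OAc)2, CH2Cl2, rt
Reagents that add atoms: none
Why: The bulky oxoammonium oxidant of the TEMPO/PhI(OAc)2 oxidation selects the primary alcohol over the hindered secondary one and cannot oxidise the tertiary one, and the aldehyde stays equatorial between two quaternary carbons.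

Step 13
Reactants: 16 C1 aldehyde with free C3 and C10 hydroxyls
Product: 17 C1 aldehyde with C3 and C10 triethylsilyl ethers
Conditions: TESOTf, 2,6-lutidine, CH2Cl2, −78 → 0 °C; aq. NaHCO3
Reagents that add atoms: triethylsilyl trifluoromethanesulfonate, CC[Si](CC)(CC)OS(=O)(=O)C(F)(F)F
Why: The silyl triflate with 2,6-lutidine silylates both the secondary and the hindered tertiary alcohol at low temperature (silyl ether protection), masking them for the strongly basic enol triflate formation in step 17.

Step 14
Reactants: 17 C1 aldehyde with C3 and C10 triethylsilyl ethers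
Product: 18 C2-vinyl oxepane bicycle with C3 and C10 triethylsilyl ethers
Conditions: Ph3PCH3Br, KHMDS, THF, 0 °C; then 17, −78 → 0 °C
Reagents that add atoms: methyltriphenylphosphonium bromide, C[P+](c1ccccc1)(c1ccccc1)c1ccccc1.[Br-]
Why: Wittig methylenation of the β-silyloxy aldehyde gives the vinyl group that supplies the second linker carbon, and the equatorial configuration at the α-carbon is the stable one.

Step 15
Reactants: 18 C2-vinyl oxepane bicycle; 10 (4S)-2-iodoenone
Product: 20 2-alkylcyclohexenone joining both halves, via 9-BBN alkylborane 19 (not isolated)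
Conditions: 9-BBN dimer, THF, rt → 40 °C; aq. Cs2CO3; then 10, Pd(dppf)Cl2 (cat.), AsPh3 (cat.), DMF, rt
Reagents that add atoms: none
Why: 9-BBN adds to the terminal carbon of the only alkene of 18 and the primary B-alkyl borane undergoes B-alkyl Suzuki–Miyaura coupling with the activated vinyl iodide at room temperature, excess borane being quenched by the aqueous base before the isopropenyl-bearing partner is added, and no stereocentre is formed or touched.

Step 16
Reactants: 20 2-alkylcyclohexenone joining both halves
Product: 21 cis-fused decalone ketal carrying the silylated oxepane half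
Conditions: Fe(acac)3 (30 mol%), PhSiH3, EtOH/HOCH2CH2OH (5:1), degassed, 60 °C
Reagents that add atoms: none
Why: An iron hydride formed from Fe(acac)3 and PhSiH3 transfers a hydrogen atom to the terminal carbon of the isopropenyl group, and the nucleophilic tertiary radical adds to the electron-poor β-carbon of the enone; reduction of the α-keto radical gives an iron enolate that ethanol protonates. The closest known reaction type is the iron-hydride-initiated reductive olefin–enone coupling (a radical Giese addition that forges quaternary–tertiary bonds), whose intramolecular versions give fused bicycles. The new cyclohexane ring closes in the 6-exo-trig mode through a chair in which the ketal-bearing tether is equatorial on the cyclohexenone. The ring-fusion CH is set cis by the stereocentre from step 5, because axial attack on the β-carbon is only possible from the face the equatorial tether reaches, whereas a trans fusion would need equatorial attack. The α-carbon is set by axial protonation of the enolate anti to the now axial CMe2 branch, that is on the convex face, which places the linker cis to that branch. The step needs hydrogen-atom transfer to the isopropenyl group in preference to the enone, which the electron-rich 1,1-disubstituted alkene secures, and silyl ethers and ketal should be inert to the neutral medium.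

Step 17
Reactants: 21 cis-fused decalone ketal
Product: 23 kinetic enol triflate, via potassium enolate 22 (not isolated)
Conditions: KHMDS, THF, −78 °C; PhNTf2, −78 → −40 °C; aq. NH4Cl
Reagents that add atoms: N-phenylbis(trifluoromethanesulfonimide), O=S(=O)(N(c1ccccc1)S(=O)(=O)C(F)(F)F)C(F)(F)F
Why: Kinetic deprotonation at −78 °C removes a hydrogen from the unhindered α-CH2 and not from the α-methine flanked by linker and ring fusion, and O-sulfonylation of the enolate fixes the double bond where the methyl-bearing alkene of the target lies, after which the linker-bearing centre is allylic and no longer epimerisable.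

Step 18
Reactants: 23 kinetic enol triflate
Product: 24 enol triflate ketone with free C3 and C10 hydroxyls
Conditions: 1 M aq. HCl, THF, 0 °C → rt
Reagents that add atoms: water, O
Why: Dilute aqueous acid hydrolyses the dioxolane and both triethylsilyl ethers while the enol triflate is inert, and short contact at or below room temperature is chosen so that the liberated ketone does not enolise towards the cis ring-fusion CH.

Step 19
Reactants: 24 enol triflate ketone
Product: 25 enol triflate with exocyclic methylene
Conditions: Zn, CH2Br2, TiCl4 (pre-formed reagent), THF/CH2Cl2, 0 °C → rt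
Reagents that add atoms: dibromomethane, BrCBr
Why: Takai–Lombardo methylenation converts the ketone into the exocyclic alkene under non-basic conditions, which should avoid epimerisation of the adjacent ring-fusion CH and tolerate the free hydroxyls and the enol triflate.

Step 20
Reactants: 25 enol triflate with exocyclic methylene
Product: 26 enol triflate spiro-epoxide
Conditions: mCPBA, NaHCO3, CH2Cl2, 0 °C
Reagents that add atoms: 3-chloroperoxybenzoic acid, OOC(=O)c1cccc(Cl)c1
Why: Peracid epoxidation (Prilezhaev reaction) should occur only at the electron-rich 1,1-disubstituted alkene, the enol triflate being too electron-poor, and from the convex face of the cis-decalin (the face of the ring-fusion hydrogens, the other being shielded by the second ring in either chair), which puts the epoxide oxygen where the tertiary hydroxyl of the target lies.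

Step 21
Reactants: 26 enol triflate spiro-epoxide
Product: 27 spiro-epoxide with the vinylic methyl in place
Conditions: trimethylboroxine, Pd(dppf)Cl2 (cat.), K2CO3, dioxane/H2O, 80 °C
Reagents that add atoms: trimethylboroxine, CB1OB(C)OB(C)O1
Why: Suzuki–Miyaura coupling of the alkenyl triflate with trimethylboroxine installs the vinylic methyl under mildly basic conditions that should leave the hindered spiro-epoxide and the free hydroxyls intact.

Step 22
Reactants: 27 spiro-epoxide with the vinylic methyl in place
Product: 28 target
Conditions: LiEt3BH (excess), THF, 0 °C → rt; aq. NH4Cl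
Reagents that add atoms: none
Why: Triethylborohydride opens the 1,1-disubstituted epoxide by SN2 attack at its CH2 carbon (hydride opening of an epoxide), turning it into the methyl group and leaving the tertiary alcohol with the configuration set in step 20, the hydroxyls only consuming hydride.

**Compound list**

1 | ethyl 4-hydroxycyclohexanecarboxylate (cis/trans mixture) | CCOC(=O)C1CCC(O)CC1 | starting material
2 | 4-hydroxy-N-methoxy-N-methylcyclohexanecarboxamide | CON(C)C(=O)C1CCC(O)CC1 | intermediate
3 | 4-bromo-2-methylbut-1-ene | C=C(C)CCBr | starting material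
4 | (3-methylbut-3-en-1-yl)magnesium bromide (not isolated) | C=C(C)CC[Mg]Br | intermediate
5 | 1-(4-hydroxycyclohexyl)-4-methylpent-4-en-1-one | C=C(C)CCC(=O)C1CCC(O)CC1 | intermediate
6 | 4-[2-(3-methylbut-3-en-1-yl)-1,3-dioxolan-2-yl]cyclohexan-1-ol | C=C(C)CCC1(OCCO1)C2CCC(O)CC2 | intermediate
7 | 4-[2-(3-methylbut-3-en-1-yl)-1,3-dioxolan-2-yl]cyclohexan-1-one | C=C(C)CCC1(OCCO1)C2CCC(=O)CC2 | intermediate
8 | (S)-trimethylsilyl enol ether of 7 (4S; enol double bond C1=C2) | C=C(C)CCC1(OCCO1)[C@@H]2CC=C(O[Si](C)(C)C)CC2 | intermediate
9 | (4S)-4-[2-(3-methylbut-3-en-1-yl)-1,3-dioxolan-2-yl]cyclohex-2-en-1-one | C=C(C)CCC1(OCCO1)[C@H]2CCC(=O)C=C2 | intermediate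
10 | (4S)-2-iodo-4-[2-(3-methylbut-3-en-1-yl)-1,3-dioxolan-2-yl]cyclohex-2-en-1-one | C=C(C)CCC1(OCCO1)[C@H]2CCC(=O)C(I)=C2 | intermediate
11 | (2E,6E)-farnesol | CC(C)=CCC/C(C)=C/CC/C(C)=C/CO | starting material
12 | tert-butyl (2E,6E)-farnesyl carbonate | CC(C)=CCC/C(C)=C/CC/C(C)=C/COC(=O)OC(C)(C)C | intermediate
13 | tert-butyl (2E)-(6S,7S,10S)-6,7:10,11-diepoxyfarnesyl carbonate | CC1(C)O[C@H]1CC[C@]2(C)O[C@H]2CC/C(C)=C/COC(=O)OC(C)(C)C | intermediate
14 | trans-fused oxepane–cyclohexane bicycle, 1,3-dioxan-2-one across C1–O/C3–O, C10–OTMS (C7-Me, C3-Me and C1 on one face; C6-H, C2-H, C3–O and C10–O on the other) | O=C1OC[C@H]2[C@]3(C)CC[C@H](O[Si](C)(C)C)C(C)(C)O[C@H]3CC[C@]2(C)O1 | intermediate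
15 | triol of the oxepane half (C1 CH2OH equatorial, C3 OH equatorial, 10S OH) | OC[C@H]1[C@]2(C)CC[C@H](O)C(C)(C)O[C@H]2CC[C@]1(C)O | intermediate
16 | C1 aldehyde of 15 with free C3 and C10 hydroxyls | O=C[C@H]1[C@]2(C)CC[C@H](O)C(C)(C)O[C@H]2CC[C@]1(C)O | intermediate
17 | C1 aldehyde with C3 and C10 triethylsilyl ethers | O=C[C@H]1[C@]2(C)CC[C@H](O[Si](CC)(CC)CC)C(C)(C)O[C@H]2CC[C@]1(C)O[Si](CC)(CC)CC | intermediate
18 | C2-vinyl oxepane bicycle with C3 and C10 triethylsilyl ethers | C=C[C@H]1[C@]2(C)CC[C@H](O[Si](CC)(CC)CC)C(C)(C)O[C@H]2CC[C@]1(C)O[Si](CC)(CC)CC | intermediate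
19 | 9-BBN alkylborane from 18, boron on the terminal carbon (not isolated) | C1CCC2CCCC1B2CC[C@H]3[C@]4(C)CC[C@H](O[Si](CC)(CC)CC)C(C)(C)O[C@H]4CC[C@]3(C)O[Si](CC)(CC)CC | intermediate
20 | (4S)-2-alkylcyclohex-2-enone: C4 carries the ketal with the isopentenyl chain, C2 carries the two-carbon linker to the bis-silylated oxepane half | C=C(C)CCC1(OCCO1)[C@H]2CCC(=O)C(CC[C@H]3[C@]4(C)CC[C@H](O[Si](CC)(CC)CC)C(C)(C)O[C@H]4CC[C@]3(C)O[Si](CC)(CC)CC)=C2 | intermediate
21 | cis-fused decalone: ring ketone, spiro-dioxolane at the future carbinol carbon, gem-dimethyl carbon next to the ring fusion; both fusion H and the α-H on one face, linker on the other | O=C1CC[C@H]2[C@@H]([C@@H]1CC[C@H]3[C@]4(C)CC[C@H](O[Si](CC)(CC)CC)C(C)(C)O[C@H]4CC[C@]3(C)O[Si](CC)(CC)CC)C(C)(C)CCC25OCCO5 | intermediate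
22 | potassium enolate of 21 on the CH2 side (not isolated) | [K+].[O-]C1=CC[C@H]2[C@@H]([C@@H]1CC[C@H]3[C@]4(C)CC[C@H](O[Si](CC)(CC)CC)C(C)(C)O[C@H]4CC[C@]3(C)O[Si](CC)(CC)CC)C(C)(C)CCC25OCCO5 | intermediate
23 | enol triflate of 21 on the CH2 side | FC(F)(F)S(=O)(=O)OC1=CC[C@H]2[C@@H]([C@@H]1CC[C@H]3[C@]4(C)CC[C@H](O[Si](CC)(CC)CC)C(C)(C)O[C@H]4CC[C@]3(C)O[Si](CC)(CC)CC)C(C)(C)CCC25OCCO5 | intermediate
24 | enol triflate with decalin ketone at the future carbinol carbon and free oxepane hydroxyls | FC(F)(F)S(=O)(=O)OC1=CC[C@H]2[C@@H]([C@@H]1CC[C@H]3[C@]4(C)CC[C@H](O)C(C)(C)O[C@H]4CC[C@]3(C)O)C(C)(C)CCC2=O | intermediate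
25 | enol triflate with exocyclic methylene at the future carbinol carbon | FC(F)(F)S(=O)(=O)OC1=CC[C@H]2[C@@H]([C@@H]1CC[C@H]3[C@]4(C)CC[C@H](O)C(C)(C)O[C@H]4CC[C@]3(C)O)C(C)(C)CCC2=C | intermediate
26 | enol triflate spiro-epoxide, epoxide oxygen on the face of the ring-fusion hydrogens | FC(F)(F)S(=O)(=O)OC1=CC[C@H]2[C@@H]([C@@H]1CC[C@H]3[C@]4(C)CC[C@H](O)C(C)(C)O[C@H]4CC[C@]3(C)O)C(C)(C)CC[C@@]25CO5 | intermediate
27 | spiro-epoxide with the ring C(Me)=CH alkene | CC1=CC[C@H]2[C@@H]([C@@H]1CC[C@H]3[C@]4(C)CC[C@H](O)C(C)(C)O[C@H]4CC[C@]3(C)O)C(C)(C)CC[C@@]25CO5 | intermediate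
28 | target | CC1=CC[C@H]2[C@@H]([C@@H]1CC[C@H]1[C@]3(C)CC[C@H](O)C(C)(C)O[C@H]3CC[C@]1(C)O)C(C)(C)CC[C@]2(C)O | target

**Summary**

Total step count: 22. Longest linear sequence: 15 steps (steps 1–7 or 8–14, then 15–22).

Steps most likely to fail:

1. Step 10 (proposed new method). What may go wrong: the tertiary cation at C3 loses a proton, or the tert-butyl carbonate is stripped by the silyl triflate, faster than the carbonate oxygen captures the cation, so the C3 oxygen is not delivered. Fallback with known chemistry: set out from 13 and take the product of the documented proton-loss mode of the same cascade, the C3-methylidene bicycle with C1 carbonate and C10 silyl ether F1. Epoxidise it with mCPBA from the equatorial face, the axial face being blocked by the 1,3-diaxial C7 methyl, to the spiro-epoxide F2. LiAlH4 then opens the epoxide at CH2 and reduces the carbonate, and an acidic work-up removes the silyl group, which returns the route at triol 15.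

2. Step 16. What may go wrong: the enolate is protonated without facial discrimination, or equilibrates at the α-carbon in the warm protic medium, so the linker-bearing centre is eroded; simple reduction of the isopropenyl group is the other loss channel. Fallback: set out from 20 and accept the cyclised material as a mixture of 21 and its α-epimer, the epi-ketone F3. Convert the mixture with TMSCl/NaI/Et3N in MeCN into the more substituted silyl enol ether F4, regenerate the lithium enolate with MeLi at −78 °C and protonate it with a hindered phenol from the convex face. This sets the α-centre in a separate, irreversible low-temperature event and comes back at 21.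

3. Step 20. What may go wrong: the peracid approaches the exocyclic alkene from both faces, which would scramble the carbinol configuration. Fallback: set out from 25 and dihydroxylate with OsO4/NMO, a bulkier reagent that should discriminate the convex face more strongly, to the primary/tertiary diol F5. Sulfonylate the primary hydroxyl selectively (TsCl, pyridine) to the monotosylate F6 and close it with K2CO3 in MeOH to the spiro-epoxide, which is 26.

Further compounds
F1 | step 10 | C3-methylidene oxepane bicycle with C1 tert-butyl carbonate and C10–OTMS | CC(C)(C)OC(=O)OC[C@H]1[C@]2(C)CC[C@H](O[Si](C)(C)C)C(C)(C)O[C@H]2CCC1=C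
F2 | step 10 | C3 spiro-epoxide of F1, oxygen equatorial | CC(C)(C)OC(=O)OC[C@H]1[C@]2(C)CC[C@H](O[Si](C)(C)C)C(C)(C)O[C@H]2CC[C@@]13CO3
F3 | step 16 | α-epimer of 21 (linker on the face of the ring-fusion hydrogens) | O=C1CC[C@H]2[C@@H]([C@H]1CC[C@H]3[C@]4(C)CC[C@H](O[Si](CC)(CC)CC)C(C)(C)O[C@H]4CC[C@]3(C)O[Si](CC)(CC)CC)C(C)(C)CCC25OCCO5
F4 | step 16 | more substituted trimethylsilyl enol ether of 21/F3 | C[Si](C)(C)OC1=C(CC[C@H]3[C@]4(C)CC[C@H](O[Si](CC)(CC)CC)C(C)(C)O[C@H]4CC[C@]3(C)O[Si](CC)(CC)CC)[C@@H]2[C@H](CC1)C5(OCCO5)CCC2(C)C
F5 | step 20 | primary/tertiary diol from 25, tertiary hydroxyl on the convex face | FC(F)(F)S(=O)(=O)OC1=CC[C@H]2[C@@H]([C@@H]1CC[C@H]3[C@]4(C)CC[C@H](O)C(C)(C)O[C@H]4CC[C@]3(C)O)C(C)(C)CC[C@]2(CO)O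
F6 | step 20 | primary monotosylate of F5 | FC(F)(F)S(=O)(=O)OC1=CC[C@H]2[C@@H]([C@@H]1CC[C@H]3[C@]4(C)CC[C@H](O)C(C)(C)O[C@H]4CC[C@]3(C)O)C(C)(C)CC[C@]2(COS(=O)(=O)c5ccc(C)cc5)O
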